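**Plan**

1. Retrosynthesis: cut first the two aryl tert-butyl ether O–C bonds and the acetate O–acyl bond, then the bond between quinone C3 (the carbon next to the acetoxy carbon C2) and C1' of its 4-hydroxyphenyl ring. Behind that come the C2–O methyl bond, the C4=O of the quinone (back to a phenol) and the C6–aryl bond, which leads to 6-bromoguaiacol and the same arylboronic acid.
2. Forward: a Suzuki coupling puts the first aryl ring on 6-bromoguaiacol, and the guaiacol benzene ring is then oxidised to the quinone ring, so no ring is built de novo. Hydrolysis frees the C2–OH, the C3 iodonium ylide is made and coupled with the second arylboronic acid, and acetylation and acid deprotection finish the route.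
3. Enabling feature: in the quinone ring the unit O=C4–C3(H)=C2–OH is a vinylogous carboxylic acid (an enolised 1,3-diketone), so C3 alone can carry a phenyliodonium ylide. C5–H beside the C6 aryl group is an ordinary enone CH. The C2 hydroxyl that activates C3 ends as the acetate, so only the tert-butyl ethers have to be removed.
4. Stereochemistry: none to set, since the target has no stereocentre.

Key step: step 5

Remark: the acetoxyquinone is a vinylogous anhydride, so the acetate is introduced late and the phenols are carried as tert-butyl ethers that are removed by anhydrous acid. Ring numbering throughout: C1=O, C2–O, C3, C4=O, C5–H, C6–aryl.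

**Route**

Step 1
Reactants: 1 2-bromo-6-methoxyphenol; 2 (4-tert-butoxyphenyl)boronic acid
Product: 3 4'-tert-butoxy-3-methoxybiphenyl-2-ol
Conditions: Pd(dppf)Cl2 (3 mol %), K2CO3 (2.5 equiv), 1,4-dioxane/H2O (4:1), 85 °C, Ar; aq. NH4Cl work-up
Reagents that add atoms: none
Why: Suzuki–Miyaura coupling of an ortho-bromophenol with an electron-rich arylboronic acid is a standard biaryl synthesis, and the free phenol, the methyl ether and the tert-butyl ether are inert to aqueous carbonate.

Step 2
Reactants: 3 4'-tert-butoxy-3-methoxybiphenyl-2-ol
Product: 4 6-(4-tert-butoxyphenyl)-2-methoxy-1,4-benzoquinone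
Conditions: salcomine [Co(salen)] (10 mol %), O2 (1 atm), DMF, rt
Reagents that add atoms: dioxygen, O=O
Why: Cobalt–salen catalysed oxygenation of a 2,6-disubstituted phenol with a free para position should give the para-quinone, as in the oxidation of 2-alkyl-6-methoxyphenols to 2-alkyl-6-methoxy-1,4-benzoquinones, and DMF disfavours para–para coupling to a diphenoquinone.

Step 3
Reactants: 4 6-(4-tert-butoxyphenyl)-2-methoxy-1,4-benzoquinone
Product: 5 6-(4-tert-butoxyphenyl)-2-hydroxy-1,4-benzoquinone
Conditions: aq. NaOH (1 M, 2.2 equiv), THF/H2O, 0 °C, degassed, Ar; then cold 1 M HCl to pH 3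
Reagents that add atoms: sodium hydroxide, [Na+].[OH-]
Why: The methoxyquinone is a vinylogous methyl ester, so hydroxide should add at C2 and expel methoxide (addition–elimination, vinylogous saponification), as in the mild alkaline hydrolysis of 2,6-dimethoxy-1,4-benzoquinone to its monohydroxy compound; the tert-butyl aryl ether tolerates base and the brief cold acidification.

Step 4
Reactants: 5 6-(4-tert-butoxyphenyl)-2-hydroxy-1,4-benzoquinone
Product: 6 6-(4-tert-butoxyphenyl)-3-(phenyliodonio)-1,4-benzoquinon-2-olate (zwitterionic phenyliodonium ylide)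
Conditions: PhI(OAc)2 (1.05 equiv), CH2Cl2, 0 °C to rt, dark; the precipitated ylide is filtered off and washed with Et2O
Reagents that add atoms: (diacetoxyiodo)benzene, CC(=O)OI(OC(C)=O)c1ccccc1
Why: 2-Hydroxy-1,4-quinones condense with (diacetoxyiodo)benzene at the carbon between the hydroxyl-bearing carbon and the carbonyl to give zwitterionic phenyliodonium ylides (the reaction known for cyclic 1,3-diketones), and C3 is the only such carbon in 5.

Step 5
Reactants: 6 6-(4-tert-butoxyphenyl)-3-(phenyliodonio)-1,4-benzoquinon-2-olate; 2 (4-tert-butoxyphenyl)boronic acid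
Product: 7 3,6-bis(4-tert-butoxyphenyl)-2-hydroxy-1,4-benzoquinone
Conditions: Pd(OAc)2 (5 mol %), P(t-Bu)3·HBF4 (10 mol %), LiOH·H2O (3 equiv), DME/H2O (4:1), rt, Ar, dark; then cold 1 M HCl
Reagents that add atoms: none
Why: The ylide is the enolate form of a quinonyl(phenyl)iodonium salt: Pd(0) should insert into the C3–I(III) bond with loss of iodobenzene to give a C3-palladated quinonolate, the hydroxide-activated boronate of 2 transmetallates its aryl group, and reductive elimination forms the C3–C1' bond and returns Pd(0). The closest known reaction type is the palladium-catalysed Suzuki-type arylation of phenyliodonium ylides of 2-hydroxy-1,4-quinones (and of cyclic 1,3-diketones) with arylboronic acids. No ring is closed and no stereocentre is formed. The step needs site selectivity between C3 and C5 and transfer of the tert-butoxyphenyl group, not the phenyl ligand on iodine. The first is settled before the step, because only C3, flanked by the C2 oxygen and the C4 carbonyl, can carry the iodonium group, while C5–H beside the C6 aryl is an ordinary enone CH; the second rests on the weaker, more polarised ylide-carbon–iodine bond and on iodobenzene being the better leaving fragment. Room temperature and exclusion of light are chosen to keep the ylide from its thermal rearrangements.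

Step 6
Reactants: 7 3,6-bis(4-tert-butoxyphenyl)-2-hydroxy-1,4-benzoquinone
Product: 8 3,6-bis(4-tert-butoxyphenyl)-1,4-benzoquinon-2-yl acetate
Conditions: Ac2O (1.5 equiv), pyridine (2 equiv), CH2Cl2, 0 °C; cold aq. citric acid wash
Reagents that add atoms: acetic anhydride, CC(=O)OC(C)=O
Why: O-Acetylation of the acidic enolic hydroxyl of a 3-substituted 2-hydroxy-1,4-quinone with acetic anhydride and pyridine is a standard esterification; 7 has no other free hydroxyl, and the non-aqueous, weakly basic medium should spare the product.

Step 7
Reactants: 8 3,6-bis(4-tert-butoxyphenyl)-1,4-benzoquinon-2-yl acetate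
Product: 9 neonambiquinone A, 3,6-bis(4-hydroxyphenyl)-1,4-benzoquinon-2-yl acetate
Conditions: TFA/CH2Cl2 (1:4), 0 °C, N2 sweep; evaporation below 20 °C
Reagents that add atoms: none
Why: Aryl tert-butyl ethers are cleaved by trifluoroacetic acid through E1 loss of the tert-butyl cation (released as 2-methylpropene), an anhydrous and non-nucleophilic acidolysis under which the enol acetate and the quinone should persist.

**Compound list**

1 | 2-bromo-6-methoxyphenol (6-bromoguaiacol) | COc1cccc(Br)c1O | starting material
2 | (4-tert-butoxyphenyl)boronic acid | CC(C)(C)Oc1ccc(B(O)O)cc1 | starting material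
3 | 4'-tert-butoxy-3-methoxybiphenyl-2-ol | COc1cccc(-c2ccc(OC(C)(C)C)cc2)c1O | intermediate
4 | 6-(4-tert-butoxyphenyl)-2-methoxy-1,4-benzoquinone | COC1=CC(=O)C=C(c2ccc(OC(C)(C)C)cc2)C1=O | intermediate
5 | 6-(4-tert-butoxyphenyl)-2-hydroxy-1,4-benzoquinone | OC1=CC(=O)C=C(c2ccc(OC(C)(C)C)cc2)C1=O | intermediate
6 | 6-(4-tert-butoxyphenyl)-3-(phenyliodonio)-1,4-benzoquinon-2-olate | [O-]C1=C([I+]c2ccccc2)C(=O)C=C(c2ccc(OC(C)(C)C)cc2)C1=O | intermediate
7 | 3,6-bis(4-tert-butoxyphenyl)-2-hydroxy-1,4-benzoquinone | OC1=C(c2ccc(OC(C)(C)C)cc2)C(=O)C=C(c2ccc(OC(C)(C)C)cc2)C1=O | intermediate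
8 | 3,6-bis(4-tert-butoxyphenyl)-1,4-benzoquinon-2-yl acetate | CC(=O)OC1=C(c2ccc(OC(C)(C)C)cc2)C(=O)C=C(c2ccc(OC(C)(C)C)cc2)C1=O | intermediate
9 | neonambiquinone A | CC(=O)OC1=C(c2ccc(O)cc2)C(=O)C=C(c2ccc(O)cc2)C1=O | target

**Summary**

Total step count: 7. Longest linear sequence: 7 steps (1 to 9); boronic acid 2 enters in steps 1 and 5.

Steps most likely to fail:

Step 5. The phenyl ligand on iodine may be transferred in place of the boronic-acid aryl group, the iodonium group may be lost by protonolysis or reduction, the ylide may rearrange thermally before it couples, or the I(III) centre may oxidatively homocouple the boronic acid. Fallback: from 5, C3–H is iodinated (iodine–morpholine complex, aq. K2CO3/THF, rt) to 6-(4-tert-butoxyphenyl)-2-hydroxy-3-iodo-1,4-benzoquinone F1. F1 is then joined with 2 in a conventional Suzuki–Miyaura coupling of the halide (Pd(PPh3)4, K2CO3, DME/H2O, 80 °C, acidic work-up), and the route is rejoined at 7.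

Step 3. Hydroxide may add in conjugate fashion at the unsubstituted ring positions, and the hydroxyquinone anion, which still has two free ring CH groups, may degrade oxidatively or self-condense in base. Fallback: from 4, the hydrolysis is postponed until both aryl groups are in place. The enol-ether carbon C3 is brominated (Br2, NaOAc, AcOH/CHCl3, 0 °C) to 3-bromo-6-(4-tert-butoxyphenyl)-2-methoxy-1,4-benzoquinone F2. Suzuki–Miyaura coupling of F2 with 2 (Pd(PPh3)4, K2CO3, dioxane/H2O, 80 °C) should give 3,6-bis(4-tert-butoxyphenyl)-2-methoxy-1,4-benzoquinone F3. Alkaline hydrolysis of the methoxy group of F3 (NaOH, MeOH/H2O, then cold dilute HCl), the classical last operation of terphenylquinone syntheses, then comes back at 7 and bypasses 5 and 6.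

Step 7. The acetyl group may be lost or may migrate from the vinylogous anhydride to the liberated phenols in acid, and the tert-butyl cation may alkylate the liberated phenol rings. Fallback: from 7, the order is inverted. The tert-butyl ethers are removed first (TFA/CH2Cl2, 0 °C) to 2-hydroxy-3,6-bis(4-hydroxyphenyl)-1,4-benzoquinone F4. Only the C2 hydroxyl, a vinylogous carboxylic acid far more acidic than the phenols, is ionised with one equivalent of NaHCO3, and the quinonolate is acetylated with one equivalent of Ac2O in THF at −20 °C, followed by cold acidification, to arrive at 9.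

**Further compounds**

F1 | step 5 | 6-(4-tert-butoxyphenyl)-2-hydroxy-3-iodo-1,4-benzoquinone | OC1=C(I)C(=O)C=C(c2ccc(OC(C)(C)C)cc2)C1=O
F2 | step 3 | 3-bromo-6-(4-tert-butoxyphenyl)-2-methoxy-1,4-benzoquinone | COC1=C(Br)C(=O)C=C(c2ccc(OC(C)(C)C)cc2)C1=O
F3 | step 3 | 3,6-bis(4-tert-butoxyphenyl)-2-methoxy-1,4-benzoquinone | COC1=C(c2ccc(OC(C)(C)C)cc2)C(=O)C=C(c2ccc(OC(C)(C)C)cc2)C1=O
F4 | step 7 | 2-hydroxy-3,6-bis(4-hydroxyphenyl)-1,4-benzoquinone | OC1=C(c2ccc(O)cc2)C(=O)C=C(c2ccc(O)cc2)C1=O
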